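(The data were computed with constants of no real substance, noise included.)

The amounts are counted first. If each target spends one partner, the flask asked about charges substrate against partner at 0.556, and this fraction of the partner charge, the load, counts the turnovers that the substrate can ask of the partner.

| flask | substrate | partner | capture agent | remark | time |
|---|---|---|---|---|---|
| Sunday's | 0.034 M | 0.090 M | 2.5 mM | run made earlier |  |
| Monday's | 0.075 M | 0.090 M | 2.5 mM | run made earlier |  |
| Friday's | 0.050 M | 0.090 M | 3.8 mM | run made earlier |  |
| flask | 0.050 M | 0.0900 M | 2.50 mM |  | 30 min |

- Sunday's (time / min: target / %, substrate / %): 1.00: 38.4, 0.8; 2.00: 71.4, 0.4; 4.00: 82.6, 0.3; 6.00: 77.2, 0; 12.0: 60.2, 0.2; 25.0: 36.3, 0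
- Monday's (time / min: target / %, substrate / %): 1.00: 29.4, 0; 2.00: 52.2, 0.4; 4.00: 68.1, 0; 6.00: 68.3, 0.8; 12.0: 55.2, 0; 25.0: 32.3, 0.2
- Friday's (time / min: target / %, substrate / %): 1.00: 33.5, 0.4; 2.00: 64.3, 0; 5.00: 76.2, 0; 10.0: 63.8, 0.3; 25.0: 35.0, 0.4

(each reading ± 0.5 percentage points)

1. the moment within 30 min at which there is most target
2. the amount of target, in percent of the substrate charged, at that time
3. the first time at which target reaches 55%, in the same percent, in min



The bench rule says that a load under one makes substrate the limiting reagent, so the peak of target should stand near the full charge whatever the load. The runs show the border of that rule, because Monday's load of 0.833 is also under one, yet its highest target reading is 68.3%, lower than the 82.6% read at Sunday's load of 0.378. The count therefore gives a ceiling, and the readings give the slope. The reckoning made here, which is not the forecast's, draws a straight line through those two readings, losing 31 percentage points per whole unit of load, and so puts the peak of the flask at 77.0%. It reckons the height and not the time. Friday's run, which the line did not use, has a load of 0.556 with more capture agent and read 76.2% at 5.00 min.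

The forecast, “Scaling Friday's curve”, gives 75% at 4.8 min, and 55% reached at 1.73 min.

The flask gives 78.2% at 4.01 min and reaches 55% at 1.63 min, so the forecast's time stands 1.20 times the simulated one, and the line at load 0.556 stands 1.2 points below the simulated peak.

    partner → second intermediate (k = 0.00887 /s)
    2 open intermediate → homo product (k = 0.0232 /M/s)
    second intermediate + capture agent → trapped intermediate (k = 0.160 /M/s)
    target → over-reaction product (k = 6.77 × 10⁻⁴ /s)
    open intermediate + second intermediate → target (k = 0.612 /M/s)
    substrate → open intermediate (k = 0.257 /s)

The neighbouring flask, charged with 0.085 M of substrate and otherwise like the flask asked about, has a load of 0.944, still under one. The same line puts its peak at 64.8%, and the neighbouring flask gives 66.2%. At 30.0 min, homo product in the neighbouring flask holds 20.0% of the substrate charged, against 10.6% in the flask asked about.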